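**Plan**

- Retrosynthesis: the C-6 methyl and C-6=C-7 enone of the hexahydroazulen-5-one are traced to a ring 6-phosphono ketone (HCHO olefination, then isomerization); the seven-membered ring is then cut at C-7–C-8; the resulting alkylidene β-ketophosphonate is cut at its C=C bond (Knoevenagel) into cyclopentane ketophosphonate 23 and oxepane–cyclohexane aldehyde 15.
- Enabling feature: quaternary C-8 (gem-dimethyl) of the seven-membered ring lies between ring-fusion C-8a and the enone β-carbon C-7, and its arm is cis on the cyclopentane to the C-4/C-5 arm on C-3a. An isopropenyl group on C-8a is therefore a latent tertiary radical placed to add 7-endo to C-7.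
- Forward, left half: geraniol → epoxy ketophosphonate → enone → diepoxide → silyl enol ether; one epoxide-opening cascade closes the oxepane and the cyclohexanone together; MeLi addition, debenzylation and oxidation give 15.
- Forward, right half: (4R)-limonene oxide → cyclopentene aldehyde → epoxide → one-carbon homologation with epoxide transposition → conjugate reduction → diazophosphonate homologation gives 23. After Knoevenagel union the seven-membered ring is closed last by MHAT radical conjugate addition; methylenation, isomerization and desilylation finish.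
- Stereochemistry: benzoxepine C-5a/C-9a from Sharpless epoxidation, C-3 from ent-Shi epoxidation, C-6 from the chair cascade, C-7 from equatorial MeLi attack. Azulenone C-8a comes from (R)-limonene, C-3 from epoxidation anti to isopropenyl, C-3a from hydride delivery to the less hindered face. Alkene isomers of 21 and 24 and diastereomers of 25 and 26 all converge.

Key step: step 18

Remark: the oxepane carbinol (3S) and the ring-fusion centres (5aR, 9aR) correspond to epoxides of opposite enantiofacial sense, so the two epoxides are set by two separate reagent-controlled oxidations; commercial (4R)-limonene 1,2-oxide is used as its cis/trans mixture, both isomers giving 17.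

**Left half**

Step 1
Reactants: 1 geraniol
Product: 2 [(2R,3R)-3-methyl-3-(4-methylpent-3-en-1-yl)oxiran-2-yl]methanol
Conditions: Ti(OiPr)4 (5 mol%), D-(−)-diethyl tartrate (7 mol%), t-BuOOH, 4 Å molecular sieves, CH2Cl2, −20 °C
Reagents that add atoms: tert-butyl hydroperoxide, CC(C)(C)OO
Why: Sharpless asymmetric epoxidation touches only the allylic alkene and, with the D-tartrate, should deliver oxygen to the face that gives the (2R,3R)-epoxide, whose carbons become C-9a and C-5a of the benzoxepine.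

Step 2
Reactants: 2 (2R,3R)-2,3-epoxygeraniol
Product: 3 [(2R,3R)-3-methyl-3-(4-methylpent-3-en-1-yl)oxiran-2-yl]methyl 4-methylbenzenesulfonate
Conditions: TsCl, Et3N, DMAP (cat.), CH2Cl2, 0 °C
Reagents that add atoms: 4-methylbenzenesulfonyl chloride, Cc1ccc(cc1)S(Cl)(=O)=O
Why: Sulfonylation of the primary alcohol activates C-1 for substitution and leaves both stereocentres untouched.

Step 3
Reactants: 3 epoxy tosylate; 4 dimethyl (2-oxopropyl)phosphonate
Product: 6 dimethyl {4-[(2R,3R)-3-methyl-3-(4-methylpent-3-en-1-yl)oxiran-2-yl]-2-oxobutyl}phosphonate, via phosphonate dianion 5 (not isolated)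
Conditions: 4, NaH, THF, 0 °C; n-BuLi, 0 °C; then 3, 0 °C to rt
Reagents that add atoms: none
Why: γ-Alkylation of a β-ketophosphonate dianion, whose terminal carbanion should displace the primary tosylate by SN2 while the fully substituted epoxide carbon blocks attack on the ring.

Step 4
Reactants: 6 epoxy ketophosphonate; 7 3-(benzyloxy)propanal
Product: 8 (4E)-7-(benzyloxy)-1-[(2R,3R)-3-methyl-3-(4-methylpent-3-en-1-yl)oxiran-2-yl]hept-4-en-3-one
Conditions: LiCl, i-Pr2NEt, MeCN, rt
Reagents that add atoms: none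
Why: Horner–Wadsworth–Emmons olefination under mild LiCl/amine conditions should give the (E)-enone, which fixes on which side of the ketone the later enol ether will lie.

Step 5
Reactants: 8 epoxy dienone
Product: 9 (4E)-7-(benzyloxy)-1-[(2R,3R)-3-{2-[(2S)-3,3-dimethyloxiran-2-yl]ethyl}-3-methyloxiran-2-yl]hept-4-en-3-one
Conditions: ent-Shi ketone (1,2:4,5-di-O-isopropylidene-β-L-erythro-2,3-hexodiulo-2,6-pyranose, 30 mol%), Oxone (2KHSO5·KHSO4·K2SO4), K2CO3, Bu4NHSO4, MeCN/CH2(OMe)2/aqueous borate buffer, 0 °C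
Reagents that add atoms: potassium peroxymonosulfate, [K+].[O-]S(=O)(=O)OO
Why: Shi epoxidation by the chiral dioxirane attacks only the electron-rich trisubstituted alkene (the enone is inert), and the L-series ketone should give the (S)-epoxide that becomes the oxepane carbinol C-3.

Step 6
Reactants: 9 diepoxy enone
Product: 10 {[(3Z)-7-(benzyloxy)-1-[(2R,3R)-3-{2-[(2S)-3,3-dimethyloxiran-2-yl]ethyl}-3-methyloxiran-2-yl]hept-3-en-3-yl]oxy}(triethyl)silane
Conditions: Et3SiH, RhCl(PPh3)3 (2 mol%), benzene, 50 °C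
Reagents that add atoms: triethylsilane, CC[SiH](CC)CC
Why: Rhodium-catalysed 1,4-hydrosilylation of the enone should give the (Z)-silyl enol ether regiospecifically on the side-chain carbon, a regiochemistry that enolization of the saturated ketone could not secure.

Step 7
Reactants: 10 diepoxy silyl enol ether
Product: 11 (3S,5aR,6R,9aR)-6-[3-(benzyloxy)propyl]-2,2,5a-trimethyl-3-[(triethylsilyl)oxy]octahydro-1-benzoxepin-7(2H)-one
Conditions: Et3SiOTf (1.1 equiv), 2,6-di-tert-butyl-4-methylpyridine, CH2Cl2, −78 °C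
Reagents that add atoms: triethylsilyl trifluoromethanesulfonate, CC[Si](CC)(CC)OS(=O)(=O)C(F)(F)F
Why: Tandem oxa-/carbacyclization: the silyl triflate activates the terminal epoxide, the internal epoxide oxygen opens it at the tertiary carbon to a bicyclic epoxonium ion, and the enol silane carbon attacks the tertiary epoxonium carbon anti through a chair; this should give the trans-fused oxepane–cyclohexanone with retention at C-3 and C-9a, inversion at C-5a and the side chain at C-6 equatorial (an axial epimer would equilibrate through the enol).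

Step 8
Reactants: 11 bicyclic ketone
Product: 13 (3S,5aR,6R,7S,9aR)-6-[3-(benzyloxy)propyl]-2,2,5a,7-tetramethyl-3,7-bis[(triethylsilyl)oxy]decahydro-1-benzoxepine, via lithium alkoxide 12 (not isolated)
Conditions: MeLi, THF/Et2O, −78 °C; then Et3SiOTf, −78 to 0 °C
Reagents that add atoms: methyllithium, [Li]C; triethylsilyl trifluoromethanesulfonate, CC[Si](CC)(CC)OS(=O)(=O)C(F)(F)F
Why: 1,2-Addition to a cyclohexanone whose axial face is blocked by the 1,3-diaxial C-5a methyl should occur equatorially (methyl equatorial, oxygen axial, 7S), and silylation of the alkoxide in the same flask masks the tertiary oxygen against later oxa-Michael addition.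

Step 9
Reactants: 13 benzyl ether
Product: 14 3-[(3S,5aR,6R,7S,9aR)-2,2,5a,7-tetramethyl-3,7-bis[(triethylsilyl)oxy]decahydro-1-benzoxepin-6-yl]propan-1-ol
Conditions: H2 (1 atm), Pd/C, EtOAc, rt
Reagents that add atoms: none
Why: Hydrogenolysis of the benzyl ether; the molecule has no alkene and the silyl ethers should survive in a neutral aprotic solvent.

Step 10
Reactants: 14 primary alcohol
Product: 15 3-[(3S,5aR,6R,7S,9aR)-2,2,5a,7-tetramethyl-3,7-bis[(triethylsilyl)oxy]decahydro-1-benzoxepin-6-yl]propanal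
Conditions: Dess–Martin periodinane, CH2Cl2, rt
Reagents that add atoms: none
Why: Dess–Martin oxidation of the only free alcohol to the aldehyde, which has no α-stereocentre to lose.

**Right half**

Step 11
Reactants: 16 (4R)-limonene 1,2-oxide
Product: 17 (3R)-6-oxo-3-(prop-1-en-2-yl)heptanal
Conditions: H5IO6, THF/H2O, 0 °C to rt
Reagents that add atoms: water, O
Why: Epoxide hydrolysis and periodate glycol cleavage in one flask open the six-membered ring; the stereocentre is not touched and both epoxide isomers converge.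

Step 12
Reactants: 17 keto aldehyde
Product: 18 (5S)-2-methyl-5-(prop-1-en-2-yl)cyclopent-1-ene-1-carbaldehyde
Conditions: piperidine, AcOH, benzene, reflux
Reagents that add atoms: none
Why: Intramolecular aldol condensation (aldehyde α-carbon onto the methyl ketone) closes the cyclopentene, with C-5 carried over from (R)-limonene.

Step 13
Reactants: 18 enal
Product: 19 (1S,2S,5R)-5-methyl-2-(prop-1-en-2-yl)-6-oxabicyclo[3.1.0]hexane-1-carbaldehyde
Conditions: 30% aqueous H2O2, NaOH (cat.), MeOH, 0 °C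
Reagents that add atoms: hydrogen peroxide, OO
Why: Weitz–Scheffer nucleophilic epoxidation of the enal only; hydroperoxide addition is reversible and ring closure should occur on the face away from the adjacent isopropenyl group, which places the future tertiary oxygen trans to it.

Step 14
Reactants: 19 epoxy aldehyde
Product: 21 2-[(2R,5S)-2-hydroxy-2-methyl-5-(prop-1-en-2-yl)cyclopentylidene]acetaldehyde (E/Z mixture), via epoxy enol ether 20 (not isolated)
Conditions: MeOCH2PPh3Cl, KN(SiMe3)2, THF, −78 to 0 °C; then 1 M aqueous HCl, THF, 0 °C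
Reagents that add atoms: (methoxymethyl)triphenylphosphonium chloride, COC[P+](c1ccccc1)(c1ccccc1)c1ccccc1.[Cl-]; water, O
Why: Wittig methoxymethylenation followed by acid hydrolysis, in which the enol ether opens the allylic epoxide C–O bond (vinylogous epoxide opening), adds one carbon and leaves the epoxide oxygen as the tertiary alcohol with its configuration retained.

Step 15
Reactants: 21 γ-hydroxy enal
Product: 22 2-[(1R,2R,5R)-2-hydroxy-2-methyl-5-(prop-1-en-2-yl)cyclopentyl]acetaldehyde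
Conditions: [(Ph3P)CuH]6 (0.5 equiv), H2O (5 equiv), benzene, rt
Reagents that add atoms: none
Why: Copper hydride conjugate reduction of the enal; hydride should reach the exocyclic β-carbon from the face of the hydroxyl, away from the C-2 methyl and the C-5 isopropenyl group, which sets C-1 with the acetaldehyde arm cis to isopropenyl from either alkene isomer and leaves the 1,1-disubstituted alkene alone.

Step 16
Reactants: 22 hydroxy aldehyde
Product: 23 dimethyl {3-[(1R,2R,5R)-2-hydroxy-2-methyl-5-(prop-1-en-2-yl)cyclopentyl]-2-oxopropyl}phosphonate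
Conditions: (MeO)2P(O)CHN2, SnCl2 (10 mol%), CH2Cl2, rt
Reagents that add atoms: dimethyl (diazomethyl)phosphonate, COP(=O)(OC)C=[N+]=[N-]
Why: Roskamp-type homologation (Lewis-acid-catalysed addition of the diazo compound to the aldehyde, hydride shift, loss of N2) turns the aldehyde directly into the β-ketophosphonate without touching the stereocentres.

**Union and endgame**

Step 17
Reactants: 23 cyclopentane β-ketophosphonate; 15 benzoxepane aldehyde
Product: 24 dimethyl {1-[(1R,2R,5R)-2-hydroxy-2-methyl-5-(prop-1-en-2-yl)cyclopentyl]-2-oxo-6-[(3S,5aR,6R,7S,9aR)-2,2,5a,7-tetramethyl-3,7-bis[(triethylsilyl)oxy]decahydro-1-benzoxepin-6-yl]hex-3-en-3-yl}phosphonate (E/Z mixture)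
Conditions: piperidine (20 mol%), AcOH (20 mol%), 4 Å molecular sieves, toluene, 40 °C
Reagents that add atoms: none
Why: Knoevenagel condensation of the active methylene with the unbranched aldehyde joins the halves and keeps the phosphonate as a second activating group; the alkene geometry is irrelevant to the next step.

Step 18
Reactants: 24 alkylidene β-ketophosphonate
Product: 25 dimethyl [(3R,3aR,8aR)-3-hydroxy-3,8,8-trimethyl-5-oxo-7-{2-[(3S,5aR,6R,7S,9aR)-2,2,5a,7-tetramethyl-3,7-bis[(triethylsilyl)oxy]decahydro-1-benzoxepin-6-yl]ethyl}decahydroazulen-6-yl]phosphonate (mixture at C-6 and C-7)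
Conditions: Fe(acac)3 (30 mol%), PhSiH3 (3 equiv), EtOH/ethylene glycol (5:1), 60 °C, 5 mM
Reagents that add atoms: none
Why: An iron hydride formed from Fe(acac)3 and PhSiH3 transfers a hydrogen atom to the CH2 terminus of the isopropenyl group (the electron-poor alkylidene is left alone), and the tertiary radical at the future C-8 adds to the β-carbon C-7 of the alkylidene β-ketophosphonate; the resulting α-keto-α-phosphono radical is reduced and protonated by ethanol. The closest known reaction type is the iron-mediated MHAT reductive olefin coupling (radical conjugate addition that builds quaternary carbons), used here intramolecularly. The ring closes in the 7-endo-trig mode; 6-exo attack on the α-carbon is polarity-mismatched and would leave an unstabilised radical. C-8 becomes quaternary but is not stereogenic, the cis ring fusion (C-3a/C-8a) is already fixed, and the new centres C-6 and C-7 need no control because steps 19 and 20 erase both, so both alkene isomers of 24 and all diastereomers of 25 converge. The step needs hydrogen-atom transfer to the 1,1-disubstituted alkene only and cyclization faster than reduction of the radical; the cis-1,2 placement of the two arms on the cyclopentane, the doubly activated acceptor with an unhindered β-CH and high dilution should secure this.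

Step 19
Reactants: 25 cyclic β-ketophosphonate
Product: 26 (3R,3aR,8aR)-3-hydroxy-3,8,8-trimethyl-6-methylidene-7-{2-[(3S,5aR,6R,7S,9aR)-2,2,5a,7-tetramethyl-3,7-bis[(triethylsilyl)oxy]decahydro-1-benzoxepin-6-yl]ethyl}octahydroazulen-5(1H)-one (C-7 epimers)
Conditions: K2CO3, 37% aqueous HCHO, THF, rt to 40 °C
Reagents that add atoms: formaldehyde, C=O
Why: Horner–Wadsworth–Emmons methylenation removes the phosphonate helper and puts the future C-6 methyl carbon exactly at the phosphonate-bearing carbon, so no ketone enolization regiochemistry has to be controlled.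

Step 20
Reactants: 26 α-methylene ketone
Product: 27 (3R,3aR,8aR)-3-hydroxy-3,6,8,8-tetramethyl-7-{2-[(3S,5aR,6R,7S,9aR)-2,2,5a,7-tetramethyl-3,7-bis[(triethylsilyl)oxy]decahydro-1-benzoxepin-6-yl]ethyl}-2,3,3a,4,8,8a-hexahydroazulen-5(1H)-one
Conditions: RhCl3·3H2O (10 mol%), EtOH, 70 °C
Reagents that add atoms: none
Why: Rhodium-hydride alkene isomerization should move the exocyclic double bond into the ring to the conjugated tetrasubstituted enone, the thermodynamic isomer, which erases the C-7 stereocentre.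

Step 21
Reactants: 27 bis(silyl ether)
Product: 28 (3R,3aR,8aR)-7-{2-[(3S,5aR,6R,7S,9aR)-3,7-dihydroxy-2,2,5a,7-tetramethyldecahydro-1-benzoxepin-6-yl]ethyl}-3-hydroxy-3,6,8,8-tetramethyl-2,3,3a,4,8,8a-hexahydroazulen-5(1H)-one
Conditions: HF·pyridine, pyridine, THF, 0 °C to rt
Reagents that add atoms: none
Why: Fluoride-mediated cleavage of both triethylsilyl ethers under buffered conditions that should spare the tertiary alcohols and the enone.

**Compound list**

1 | geraniol, (2E)-3,7-dimethylocta-2,6-dien-1-ol | CC(C)=CCC/C(C)=C/CO | starting material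
2 | [(2R,3R)-3-methyl-3-(4-methylpent-3-en-1-yl)oxiran-2-yl]methanol | CC(C)=CCC[C@@]1(C)O[C@@H]1CO | intermediate
3 | [(2R,3R)-3-methyl-3-(4-methylpent-3-en-1-yl)oxiran-2-yl]methyl 4-methylbenzenesulfonate | CC(C)=CCC[C@@]1(C)O[C@@H]1COS(=O)(=O)c1ccc(C)cc1 | intermediate
4 | dimethyl (2-oxopropyl)phosphonate | CC(=O)CP(=O)(OC)OC | starting material
5 | sodium lithium dianion of dimethyl (2-oxopropyl)phosphonate | [Na+].[Li+].[CH2-]C(=O)[CH-]P(=O)(OC)OC | intermediate
6 | dimethyl {4-[(2R,3R)-3-methyl-3-(4-methylpent-3-en-1-yl)oxiran-2-yl]-2-oxobutyl}phosphonate | CC(C)=CCC[C@@]1(C)O[C@@H]1CCC(=O)CP(=O)(OC)OC | intermediate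
7 | 3-(benzyloxy)propanal | O=CCCOCc1ccccc1 | starting material
8 | (4E)-7-(benzyloxy)-1-[(2R,3R)-3-methyl-3-(4-methylpent-3-en-1-yl)oxiran-2-yl]hept-4-en-3-one | CC(C)=CCC[C@@]1(C)O[C@@H]1CCC(=O)/C=C/CCOCc1ccccc1 | intermediate
9 | (4E)-7-(benzyloxy)-1-[(2R,3R)-3-{2-[(2S)-3,3-dimethyloxiran-2-yl]ethyl}-3-methyloxiran-2-yl]hept-4-en-3-one | CC1(C)O[C@H]1CC[C@@]2(C)O[C@@H]2CCC(=O)/C=C/CCOCc1ccccc1 | intermediate
10 | {[(3Z)-7-(benzyloxy)-1-[(2R,3R)-3-{2-[(2S)-3,3-dimethyloxiran-2-yl]ethyl}-3-methyloxiran-2-yl]hept-3-en-3-yl]oxy}(triethyl)silane | CC1(C)O[C@H]1CC[C@@]2(C)O[C@@H]2CC/C(O[Si](CC)(CC)CC)=C/CCCOCc1ccccc1 | intermediate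
11 | (3S,5aR,6R,9aR)-6-[3-(benzyloxy)propyl]-2,2,5a-trimethyl-3-[(triethylsilyl)oxy]octahydro-1-benzoxepin-7(2H)-one | c1ccccc1COCCC[C@@H]2[C@@]3(C)CC[C@H](O[Si](CC)(CC)CC)C(C)(C)O[C@@H]3CCC2=O | intermediate
12 | lithium (3S,5aR,6R,7S,9aR)-6-[3-(benzyloxy)propyl]-2,2,5a,7-tetramethyl-3-[(triethylsilyl)oxy]decahydro-1-benzoxepin-7-olate | c1ccccc1COCCC[C@@H]2[C@@]3(C)CC[C@H](O[Si](CC)(CC)CC)C(C)(C)O[C@@H]3CC[C@]2(C)[O-].[Li+] | intermediate
13 | (3S,5aR,6R,7S,9aR)-6-[3-(benzyloxy)propyl]-2,2,5a,7-tetramethyl-3,7-bis[(triethylsilyl)oxy]decahydro-1-benzoxepine | c1ccccc1COCCC[C@@H]2[C@@]3(C)CC[C@H](O[Si](CC)(CC)CC)C(C)(C)O[C@@H]3CC[C@]2(C)O[Si](CC)(CC)CC | intermediate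
14 | 3-[(3S,5aR,6R,7S,9aR)-2,2,5a,7-tetramethyl-3,7-bis[(triethylsilyl)oxy]decahydro-1-benzoxepin-6-yl]propan-1-ol | OCCC[C@@H]2[C@@]3(C)CC[C@H](O[Si](CC)(CC)CC)C(C)(C)O[C@@H]3CC[C@]2(C)O[Si](CC)(CC)CC | intermediate
15 | 3-[(3S,5aR,6R,7S,9aR)-2,2,5a,7-tetramethyl-3,7-bis[(triethylsilyl)oxy]decahydro-1-benzoxepin-6-yl]propanal | O=CCC[C@@H]2[C@@]3(C)CC[C@H](O[Si](CC)(CC)CC)C(C)(C)O[C@@H]3CC[C@]2(C)O[Si](CC)(CC)CC | intermediate
16 | (4R)-limonene 1,2-oxide, (4R)-1-methyl-4-(prop-1-en-2-yl)-7-oxabicyclo[4.1.0]heptane, cis/trans mixture | CC12OC1C[C@@H](CC2)C(C)=C | starting material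
17 | (3R)-6-oxo-3-(prop-1-en-2-yl)heptanal | CC(=C)[C@@H](CC=O)CCC(C)=O | intermediate
18 | (5S)-2-methyl-5-(prop-1-en-2-yl)cyclopent-1-ene-1-carbaldehyde | CC(=C)[C@@H]1CCC(C)=C1C=O | intermediate
19 | (1S,2S,5R)-5-methyl-2-(prop-1-en-2-yl)-6-oxabicyclo[3.1.0]hexane-1-carbaldehyde (epoxide trans to isopropenyl) | CC(=C)[C@@H]1CC[C@@]2(C)O[C@@]12C=O | intermediate
20 | (2S,5R)-1-(2-methoxyethenyl)-5-methyl-2-(prop-1-en-2-yl)-6-oxabicyclo[3.1.0]hexane, epoxide as in 19, E/Z mixture | CC(=C)[C@@H]1CC[C@@]2(C)O[C@@]12C=COC | intermediate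
21 | 2-[(2R,5S)-2-hydroxy-2-methyl-5-(prop-1-en-2-yl)cyclopentylidene]acetaldehyde, E/Z mixture | CC(=C)[C@@H]1CC[C@@](C)(O)C1=CC=O | intermediate
22 | 2-[(1R,2R,5R)-2-hydroxy-2-methyl-5-(prop-1-en-2-yl)cyclopentyl]acetaldehyde | CC(=C)[C@@H]1CC[C@@](C)(O)[C@@H]1CC=O | intermediate
23 | dimethyl {3-[(1R,2R,5R)-2-hydroxy-2-methyl-5-(prop-1-en-2-yl)cyclopentyl]-2-oxopropyl}phosphonate | CC(=C)[C@@H]1CC[C@@](C)(O)[C@@H]1CC(=O)CP(=O)(OC)OC | intermediate
24 | dimethyl {1-[(1R,2R,5R)-2-hydroxy-2-methyl-5-(prop-1-en-2-yl)cyclopentyl]-2-oxo-6-[(3S,5aR,6R,7S,9aR)-2,2,5a,7-tetramethyl-3,7-bis[(triethylsilyl)oxy]decahydro-1-benzoxepin-6-yl]hex-3-en-3-yl}phosphonate, E/Z mixture | CC(=C)[C@@H]1CC[C@@](C)(O)[C@@H]1CC(=O)C(=CCC[C@@H]2[C@@]3(C)CC[C@H](O[Si](CC)(CC)CC)C(C)(C)O[C@@H]3CC[C@]2(C)O[Si](CC)(CC)CC)P(=O)(OC)OC | intermediate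
25 | dimethyl [(3R,3aR,8aR)-3-hydroxy-3,8,8-trimethyl-5-oxo-7-{2-[(3S,5aR,6R,7S,9aR)-2,2,5a,7-tetramethyl-3,7-bis[(triethylsilyl)oxy]decahydro-1-benzoxepin-6-yl]ethyl}decahydroazulen-6-yl]phosphonate, mixture at C-6 and C-7 | COP(=O)(OC)C1C(CC[C@@H]2[C@@]3(C)CC[C@H](O[Si](CC)(CC)CC)C(C)(C)O[C@@H]3CC[C@]2(C)O[Si](CC)(CC)CC)C(C)(C)[C@@H]4CC[C@@](C)(O)[C@@H]4CC1=O | intermediate
26 | (3R,3aR,8aR)-3-hydroxy-3,8,8-trimethyl-6-methylidene-7-{2-[(3S,5aR,6R,7S,9aR)-2,2,5a,7-tetramethyl-3,7-bis[(triethylsilyl)oxy]decahydro-1-benzoxepin-6-yl]ethyl}octahydroazulen-5(1H)-one, C-7 epimers | C=C1C(CC[C@@H]2[C@@]3(C)CC[C@H](O[Si](CC)(CC)CC)C(C)(C)O[C@@H]3CC[C@]2(C)O[Si](CC)(CC)CC)C(C)(C)[C@@H]4CC[C@@](C)(O)[C@@H]4CC1=O | intermediate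
27 | (3R,3aR,8aR)-3-hydroxy-3,6,8,8-tetramethyl-7-{2-[(3S,5aR,6R,7S,9aR)-2,2,5a,7-tetramethyl-3,7-bis[(triethylsilyl)oxy]decahydro-1-benzoxepin-6-yl]ethyl}-2,3,3a,4,8,8a-hexahydroazulen-5(1H)-one | CC1=C(CC[C@@H]2[C@@]3(C)CC[C@H](O[Si](CC)(CC)CC)C(C)(C)O[C@@H]3CC[C@]2(C)O[Si](CC)(CC)CC)C(C)(C)[C@@H]4CC[C@@](C)(O)[C@@H]4CC1=O | intermediate
28 | (3R,3aR,8aR)-7-{2-[(3S,5aR,6R,7S,9aR)-3,7-dihydroxy-2,2,5a,7-tetramethyldecahydro-1-benzoxepin-6-yl]ethyl}-3-hydroxy-3,6,8,8-tetramethyl-2,3,3a,4,8,8a-hexahydroazulen-5(1H)-one | CC1=C(CC[C@@H]2[C@@]3(C)CC[C@H](O)C(C)(C)O[C@@H]3CC[C@]2(C)O)C(C)(C)[C@@H]2CC[C@@](C)(O)[C@@H]2CC1=O | target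

**Count and risks**

Total steps: 21. Longest linear sequence: 15 (steps 1–10, then 17–21); the right half (steps 11–16) joins at step 17.

Steps most likely to fail:

1. Step 18 (ring closure by radical conjugate addition). The tertiary radical may be reduced, or may abstract hydrogen within the molecule, before the seven-membered ring closes; hydrogen-atom transfer to the acceptor may also compete. The fallback sets out from 15 and 22 and returns to the route at 25; it forms the C-7–C-8 bond without a ring constraint and closes the ring by a polar acylation. Horner–Wadsworth–Emmons reaction of 15 with tetramethyl methylenebis(phosphonate) and NaH would give the (E)-vinylphosphonate F1. Oxidation of 22 with pyridinium dichromate (C5H5NH)2Cr2O7 in MeOH/DMF would give the methyl ester F2. Intermolecular MHAT coupling of F2 with F1 (Fe(acac)3, PhSiH3, EtOH) would give the phosphonate ester F3. LiN(iPr)2 would then close the ring by intramolecular acylation of the α-phosphonate carbanion by the ester (Dieckmann-type), which gives 25.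

2. Step 7 (epoxide-opening cascade). The two epoxides of 10 are of opposite enantiofacial sense, so folding of the epoxonium ion into the chair needed for trans fusion may be slow; 6-exo opening or loss of the enol silane by protodesilylation could then compete. The fallback sets out from 8 and returns at 11; it builds the two rings in separate steps so that C-3 is set independently of the carbocyclization. Hydrosilylation of 8 (Et3SiH, RhCl(PPh3)3) would give the mono-epoxy silyl enol ether F4. MeAlCl2 (CH2Cl2, −78 °C) would trigger the epoxide-initiated cyclization onto the enol silane and give the hydroxy cyclohexanone F5. Epoxidation of the remaining trisubstituted alkene with the ent-Shi ketone and Oxone would give the hydroxy (S)-epoxide F6. Camphorsulfonic acid would promote 7-endo opening at the tertiary epoxide carbon by the ring hydroxyl and give the oxepanol F7, and Et3SiOTf/2,6-lutidine would silylate it to 11.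

3. Step 17 (Knoevenagel union). Condensation of the hindered active methylene may be slow, and the alkylidene may lose conjugation by migration of its double bond toward the side chain. The fallback sets out from 23 (with 15) and returns at 27; it uses an olefination in place of the condensation and restores the enone by dehydrogenation. C-Methylation of 23 (K2CO3, MeI, acetone) would give the α-methyl β-ketophosphonate F8. Horner–Wadsworth–Emmons reaction of F8 with 15 (Ba(OH)2, THF/H2O) would give the (E)-α-methyl enone F9. MHAT cyclization of F9 under the conditions of step 18 would give the saturated α-methyl ketone F10, and IBX (DMSO, 70 °C) would dehydrogenate it on the more substituted side to 27.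

Further compounds
F1 | step 18 | dimethyl {(1E)-4-[(3S,5aR,6R,7S,9aR)-2,2,5a,7-tetramethyl-3,7-bis[(triethylsilyl)oxy]decahydro-1-benzoxepin-6-yl]but-1-en-1-yl}phosphonate | COP(=O)(OC)/C=C/CC[C@@H]2[C@@]3(C)CC[C@H](O[Si](CC)(CC)CC)C(C)(C)O[C@@H]3CC[C@]2(C)O[Si](CC)(CC)CC
F2 | step 18 | methyl 2-[(1R,2R,5R)-2-hydroxy-2-methyl-5-(prop-1-en-2-yl)cyclopentyl]acetate | CC(=C)[C@@H]1CC[C@@](C)(O)[C@@H]1CC(=O)OC
F3 | step 18 | methyl 2-[(1R,2R,5R)-5-{3-[(dimethoxyphosphoryl)methyl]-2-methyl-5-[(3S,5aR,6R,7S,9aR)-2,2,5a,7-tetramethyl-3,7-bis[(triethylsilyl)oxy]decahydro-1-benzoxepin-6-yl]pentan-2-yl}-2-hydroxy-2-methylcyclopentyl]acetate, epimers at the phosphonomethyl-bearing carbon | COP(=O)(OC)CC(CC[C@@H]2[C@@]3(C)CC[C@H](O[Si](CC)(CC)CC)C(C)(C)O[C@@H]3CC[C@]2(C)O[Si](CC)(CC)CC)C(C)(C)[C@@H]4CC[C@@](C)(O)[C@@H]4CC(=O)OC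
F4 | step 7 | {[(3Z)-7-(benzyloxy)-1-[(2R,3R)-3-methyl-3-(4-methylpent-3-en-1-yl)oxiran-2-yl]hept-3-en-3-yl]oxy}(triethyl)silane | CC(C)=CCC[C@@]1(C)O[C@@H]1CC/C(O[Si](CC)(CC)CC)=C/CCCOCc1ccccc1
F5 | step 7 | (2R,3R,4R)-2-[3-(benzyloxy)propyl]-4-hydroxy-3-methyl-3-(4-methylpent-3-en-1-yl)cyclohexan-1-one | c1ccccc1COCCC[C@@H]2[C@@](C)(CCC=C(C)C)[C@H](O)CCC2=O
F6 | step 7 | (2R,3R,4R)-2-[3-(benzyloxy)propyl]-3-{2-[(2S)-3,3-dimethyloxiran-2-yl]ethyl}-4-hydroxy-3-methylcyclohexan-1-one | c1ccccc1COCCC[C@@H]2[C@@](C)(CC[C@@H]3OC3(C)C)[C@H](O)CCC2=O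
F7 | step 7 | (3S,5aR,6R,9aR)-6-[3-(benzyloxy)propyl]-3-hydroxy-2,2,5a-trimethyloctahydro-1-benzoxepin-7(2H)-one | c1ccccc1COCCC[C@@H]2[C@@]3(C)CC[C@H](O)C(C)(C)O[C@@H]3CCC2=O
F8 | step 17 | dimethyl {4-[(1R,2R,5R)-2-hydroxy-2-methyl-5-(prop-1-en-2-yl)cyclopentyl]-3-oxobutan-2-yl}phosphonate, epimers at C-2 of the butane chain | CC(=C)[C@@H]1CC[C@@](C)(O)[C@@H]1CC(=O)C(C)P(=O)(OC)OC
F9 | step 17 | (3E)-1-[(1R,2R,5R)-2-hydroxy-2-methyl-5-(prop-1-en-2-yl)cyclopentyl]-3-methyl-6-[(3S,5aR,6R,7S,9aR)-2,2,5a,7-tetramethyl-3,7-bis[(triethylsilyl)oxy]decahydro-1-benzoxepin-6-yl]hex-3-en-2-one | CC(=C)[C@@H]1CC[C@@](C)(O)[C@@H]1CC(=O)/C(C)=C/CC[C@@H]2[C@@]3(C)CC[C@H](O[Si](CC)(CC)CC)C(C)(C)O[C@@H]3CC[C@]2(C)O[Si](CC)(CC)CC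
F10 | step 17 | (3R,3aR,8aR)-3-hydroxy-3,6,8,8-tetramethyl-7-{2-[(3S,5aR,6R,7S,9aR)-2,2,5a,7-tetramethyl-3,7-bis[(triethylsilyl)oxy]decahydro-1-benzoxepin-6-yl]ethyl}octahydroazulen-5(1H)-one, epimers at C-6 and C-7 | CC1C(CC[C@@H]2[C@@]3(C)CC[C@H](O[Si](CC)(CC)CC)C(C)(C)O[C@@H]3CC[C@]2(C)O[Si](CC)(CC)CC)C(C)(C)[C@@H]4CC[C@@](C)(O)[C@@H]4CC1=O
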